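## Retrosynthetic overview

1. Ring locants: O1, C2 (CHPr), C3 (amide C=O), N4, C5–C27, C28 (ester C=O). The 28-membered ring is the only ring and is formed last, by Suzuki–Miyaura closure of the C13–C14 diene bond.
2. Before that, a Wittig union (C26=C27) and an amide union (N4–C3) join a keto aldehyde (C14–C26), a linker acid (O1–C3 with C27/C28) and an aminotriol alkenyl iodide (C5–C13).
3. Key step: the C21–C22 bond of the keto aldehyde is made by a 1,2-shift of an alkyl chain from boron to the α-carbon of a bromomethyl ketone.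
4. The bromomethyl ketone comes from cyclohex-2-en-1-one (asymmetric ethyl addition sets C16, ozonolytic ring opening, Takai–Utimoto olefination, diazoketone/HBr). C25 comes from (R)-2-methylpent-4-en-1-ol and C2 from (S)-2-hydroxypentanoic acid.
5. Aminotriol: anti-carbomagnesiation of propargyl alcohol (C12=C13 geometry), cross-metathesis with an (S)-epichlorohydrin-derived chlorohydrin (C6), then a new tungsten-catalysed hydroxyl-directed anti-dihydroxylation (C8, C9).

Assumption: (R)-2-methylpent-4-en-1-ol, diethylzinc and the two Grignard solutions are bought as catalogue items; Bpin means 4,4,5,5-tetramethyl-1,3,2-dioxaborolan-2-yl.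

## Route

Step 1
Reactants: 1 cyclohex-2-en-1-one; 2 diethylzinc
Product: 4 [(3R)-3-ethylcyclohex-1-en-1-yl]oxy(trimethyl)silane, via zinc enolate 3 (not isolated)
Conditions: Cu(OTf)2 (2 mol%), (R,S,S)-BINOL bis(1-phenylethyl)amine phosphoramidite (4 mol%), toluene, −30 °C; then TMSOTf, −30 °C → rt
Reagents that add atoms: trimethylsilyl trifluoromethanesulfonate, C[Si](C)(C)OS(=O)(=O)C(F)(F)F
Why: Copper-catalysed asymmetric conjugate addition sets the (R) centre that becomes C16 by ligand control of the enone face (the antipodal ligand is the one known to give the (S)-ketone), and the regiodefined zinc enolate is silylated on oxygen so that the later ring cleavage falls at C1=C2.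

Step 2
Reactants: 4 [(3R)-3-ethylcyclohex-1-en-1-yl]oxy(trimethyl)silane
Product: 6 (5R)-5-ethyl-6-oxohexanoic acid, via methoxy hydroperoxide 5 (not isolated)
Conditions: O3, CH2Cl2/MeOH (5:1), −78 °C; then Me2S, −78 °C → rt
Reagents that add atoms: ozone, [O-][O+]=O
Why: Ozonolysis of the electron-rich silyl enol ether cleaves C1=C2 regiospecifically to a carboxyl group (the silyl ester is methanolysed on warming) and an aldehyde, and the neutral reductive work-up leaves the α-stereocentre intact.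

Step 3
Reactants: 6 (5R)-5-ethyl-6-oxohexanoic acid
Product: 9 (5R,6E)-5-ethyl-7-(Bpin)hept-6-enoic acid, via silyl ester aldehyde 7 (not isolated), via silyl ester boronate 8 (not isolated)
Conditions: N,O-bis(trimethylsilyl)acetamide (1.05 equiv), THF, rt; then CrCl2 (8 equiv), Cl2CHBpin (2 equiv), LiI (4 equiv), THF, rt; aq. NH4Cl work-up
Reagents that add atoms: 2-(dichloromethyl)-4,4,5,5-tetramethyl-1,3,2-dioxaborolane, ClC(Cl)B1OC(C)(C)C(C)(C)O1
Why: Takai–Utimoto boryl olefination (gem-dichromium reagent from the dihalomethylboronate and CrCl2) converts the aldehyde into the E-alkenylboronate under non-basic conditions that do not epimerise the α-centre, the acid being masked in the flask as its trimethylsilyl ester.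

Step 4
Reactants: 9 (5R,6E)-5-ethyl-7-(Bpin)hept-6-enoic acid
Product: 12 (6R,7E)-1-bromo-6-ethyl-8-(Bpin)oct-7-en-2-one, via acid chloride 10 (not isolated), via diazoketone 11 (not isolated)
Conditions: (COCl)2, cat. DMF, CH2Cl2, 0 °C → rt, evaporate; TMSCHN2 (2 equiv), MeCN/THF, 0 °C; then 48% aq. HBr, 0 °C
Reagents that add atoms: (trimethylsilyl)diazomethane, C[Si](C)(C)C=[N+]=[N-]; hydrogen bromide, Br
Why: Acid chloride formation, C-acylation of the silyl diazomethane (first stage of an Arndt–Eistert sequence) and hydrobromination of the diazoketone with loss of N2 give the bromomethyl ketone without exposing the alkenylboronate to base or to organometallics.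

Step 5
Reactants: 13 (2R)-2-methylpent-4-en-1-ol; 12 (6R,7E)-1-bromo-6-ethyl-8-(Bpin)oct-7-en-2-one
Product: 15 (2R,11R,12E)-11-ethyl-1-hydroxy-2-methyl-13-(Bpin)tridec-12-en-7-one, via alkylborane 14 (not isolated)
Conditions: 13, 9-BBN-H (2.05 equiv), THF, 0 °C → rt; then 12, potassium 2,6-di-tert-butylphenoxide (1.1 equiv), THF, 0 °C → rt; pH 7 buffer work-up without oxidant
Reagents that add atoms: none
Why: Key step: hydroboration puts boron on the terminal carbon of 13 (the hydroxyl is masked in the flask as its borinate), the aryloxide turns 12 into its α-bromo enolate, which adds through carbon to the trialkylborane, and the primary alkyl group then undergoes an anionotropic 1,2-shift from boron to carbon with loss of bromide (organoborane α-alkylation of an α-bromo ketone, in which the bridgehead bonds of the 9-BBN cage migrate poorly), forging C21–C22 without touching either stereocentre or the alkenylboronate.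

Step 6
Reactants: 15 (2R,11R,12E)-11-ethyl-1-hydroxy-2-methyl-13-(Bpin)tridec-12-en-7-one
Product: 16 (2R,11R,12E)-11-ethyl-2-methyl-7-oxo-13-(Bpin)tridec-12-enal
Conditions: TEMPO (10 mol%), PhI(OAc)2 (1.2 equiv), CH2Cl2, rt
Reagents that add atoms: none
Why: TEMPO-catalysed oxidation with PhI(OAc)2 stops at the aldehyde, is mild enough not to epimerise C2, and does not touch the ketone or the alkenylboronate.

Step 7
Reactants: 17 (2S)-2-hydroxypentanoic acid; 18 2-bromopropanoyl bromide
Product: 19 (2S)-2-[(2-bromopropanoyl)oxy]pentanoic acid (both epimers at the CHBr carbon)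
Conditions: pyridine, CH2Cl2, −10 °C → rt; dilute aq. HCl work-up
Reagents that add atoms: none
Why: O-Acylation of the α-hydroxy acid by the acyl bromide (any mixed anhydride is hydrolysed on work-up) builds the O1–C28 ester without breaking a bond at the (S) centre, and the CHBr centre is destroyed later.

Step 8
Reactants: 20 prop-2-yn-1-ol; 21 but-3-en-1-ylmagnesium bromide
Product: 23 (2Z)-2-(iodomethylidene)hex-5-en-1-ol, via alkenylmagnesium alkoxide 22 (not isolated)
Conditions: 21 (2.5 equiv), CuI (15 mol%), THF, −20 °C → rt; then iodine, THF, −78 → 0 °C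
Reagents that add atoms: iodine, [I][I]
Why: Copper-catalysed anti-carbomagnesiation of the propargylic magnesium alkoxide places the butenyl group on the internal carbon and magnesium on the terminal carbon cis to CH2O (five-membered chelate), and iodinolysis with retention gives the Z-iodoalkene that fixes the C12=C13 geometry.

Step 9
Reactants: 23 (2Z)-2-(iodomethylidene)hex-5-en-1-ol
Product: 24 (1Z)-1-iodo-2-(methoxymethyl)hexa-1,5-diene
Conditions: NaH, MeI, THF, 0 °C → rt
Reagents that add atoms: iodomethane, CI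
Why: Williamson etherification of the allylic alkoxide with iodomethane, to which the alkenyl iodide and the terminal alkene are inert.

Step 10
Reactants: 25 (S)-2-(chloromethyl)oxirane; 26 vinylmagnesium bromide
Product: 27 (2S)-1-chloropent-4-en-2-ol
Conditions: CuI (10 mol%), THF, −40 → −20 °C; aq. NH4Cl
Reagents that add atoms: none
Why: Copper-catalysed Grignard opening of the epoxide at its unsubstituted carbon is faster than chloride displacement and breaks no bond at the stereocentre, so the (S)-epoxide gives the (S)-chlorohydrin that becomes C6.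

Step 11
Reactants: 24 (1Z)-1-iodo-2-(methoxymethyl)hexa-1,5-diene; 27 (2S)-1-chloropent-4-en-2-ol
Product: 28 (2S,4E,8Z)-1-chloro-9-iodo-8-(methoxymethyl)nona-4,8-dien-2-ol
Conditions: second-generation Hoveyda–Grubbs catalyst (5 mol%), 27 (3 equiv), CH2Cl2, 40 °C; E isomer purified on AgNO3-impregnated silica
Reagents that add atoms: none
Why: Olefin cross-metathesis between the two terminal alkenes (excess of the cheap partner, trisubstituted iodoalkene inert) gives mainly the E-alkene with release of ethene, and the minor Z isomer is removed.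

Step 12
Reactants: 28 (2S,4E,8Z)-1-chloro-9-iodo-8-(methoxymethyl)nona-4,8-dien-2-ol
Product: 29 (2S,4E,8Z)-1-azido-9-iodo-8-(methoxymethyl)nona-4,8-dien-2-ol
Conditions: NaN3, cat. Bu4NI, DMF, 65 °C
Reagents that add atoms: sodium azide, [Na+].[N-]=[N+]=[N-]
Why: SN2 displacement of the primary chloride by azide (directly or through the terminal epoxide, in both cases without breaking a bond at C2) installs the masked amine.

Step 13
Reactants: 29 (2S,4E,8Z)-1-azido-9-iodo-8-(methoxymethyl)nona-4,8-dien-2-ol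
Product: 31 (2S,4S,5R,8Z)-1-azido-9-iodo-8-(methoxymethyl)non-8-ene-2,4,5-triol, via epoxy alcohol 30 (not isolated)
Conditions: WO2(acac)2 (10 mol%), C2-symmetric bishydroxamic acid ligand from trans-cyclohexane-1,2-diamine (12 mol%, the enantiomer that delivers the (S,S)-epoxide), 30% aq. H2O2 (2 equiv), NaCl, CH2Cl2, rt; then 45 °C
Reagents that add atoms: hydrogen peroxide, OO; water, O
Why: Proposed new method: a one-flask hydroxyl-directed, catalyst-controlled anti-dihydroxylation of a homoallylic alcohol, in which the hexavalent tungsten peroxo complex of the chiral bishydroxamic acid, bound to the C2 alkoxide, epoxidises only the nearby C4=C5 alkene on the ligand-defined face to give the (S,S)-epoxide 30, and the same Lewis acidic tungsten, held in a six-membered chelate by the alkoxide and the epoxide oxygen, then lets water attack the distal carbon C5 with inversion while C4 keeps its oxygen, which sets C4 (S) and C5 (R); the closest known reactions are the tungsten–bishydroxamic acid epoxidation of homoallylic alcohols with aqueous H2O2, the metal-templated distal opening of chelated epoxy alcohols and the molybdenum-catalysed anti-dihydroxylation of allylic alcohols.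

Step 14
Reactants: 31 (2S,4S,5R,8Z)-1-azido-9-iodo-8-(methoxymethyl)non-8-ene-2,4,5-triol
Product: 32 (2S,4S,5R,8Z)-1-amino-9-iodo-8-(methoxymethyl)non-8-ene-2,4,5-triol
Conditions: PMe3 (1.5 equiv), THF/H2O (10:1), rt
Reagents that add atoms: none
Why: Staudinger reduction is selective for the azide and leaves the iodoalkene, the allylic ether and the triol untouched.

Step 15
Reactants: 32 (2S,4S,5R,8Z)-1-amino-9-iodo-8-(methoxymethyl)non-8-ene-2,4,5-triol; 19 (2S)-2-[(2-bromopropanoyl)oxy]pentanoic acid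
Product: 33 (2S)-1-oxo-1-{[(2S,4S,5R,8Z)-2,4,5-trihydroxy-9-iodo-8-(methoxymethyl)non-8-en-1-yl]amino}pentan-2-yl 2-bromopropanoate
Conditions: EDC·HCl, HOAt, CH2Cl2/DMF, 0 °C
Reagents that add atoms: none
Why: Carbodiimide/HOAt amidation acylates the primary amine far faster than the three hydroxyl groups, and the low temperature without added base limits epimerisation of the α-acyloxy acid and N-alkylation by the secondary bromide.

Step 16
Reactants: 33 (2S)-1-oxo-1-{[(2S,4S,5R,8Z)-2,4,5-trihydroxy-9-iodo-8-(methoxymethyl)non-8-en-1-yl]amino}pentan-2-yl 2-bromopropanoate; 16 (2R,11R,12E)-11-ethyl-2-methyl-7-oxo-13-(Bpin)tridec-12-enal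
Product: 35 (2S)-1-oxo-1-{[(2S,4S,5R,8Z)-2,4,5-trihydroxy-9-iodo-8-(methoxymethyl)non-8-en-1-yl]amino}pentan-2-yl (2E,4R,13R,14E)-13-ethyl-2,4-dimethyl-9-oxo-15-(Bpin)pentadeca-2,14-dienoate, via phosphonium bromide 34 (not isolated)
Conditions: PPh3 (1.3 equiv), MeCN, 55 °C; then 16 (1.0 equiv), iPr2NEt (1.5 equiv), CH2Cl2, 40 °C
Reagents that add atoms: none
Why: SN2 attack of PPh3 on the α-bromo ester gives the ester-stabilised phosphonium salt, whose ylide (mild amine base) undergoes an E-selective Wittig olefination with the aldehyde rather than the ketone to form the C26=C27 trisubstituted enoate without epimerising C25.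

Step 17
Reactants: 35 (2S)-1-oxo-1-{[(2S,4S,5R,8Z)-2,4,5-trihydroxy-9-iodo-8-(methoxymethyl)non-8-en-1-yl]amino}pentan-2-yl (2E,4R,13R,14E)-13-ethyl-2,4-dimethyl-9-oxo-15-(Bpin)pentadeca-2,14-dienoate
Product: 36 (2S,6S,8S,9R,12Z,14E,16R,25R,26E)-16-ethyl-6,8,9-trihydroxy-12-(methoxymethyl)-25,27-dimethyl-2-propyl-1-oxa-4-azacyclooctacosa-12,14,26-triene-3,20,28-trione (target)
Conditions: Pd(PPh3)4 (20 mol%), TlOEt (3 equiv), THF/H2O (3:1), rt, 1 mM
Reagents that add atoms: none
Why: Intramolecular Suzuki–Miyaura coupling (oxidative addition of zerovalent palladium into the carbon–iodine bond, TlOEt-accelerated transmetalation from boron, reductive elimination) at high dilution closes the 28-membered ring at C13–C14 with retention of both alkene geometries and tolerates the free triol, the amide, the ester and the ketone.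

## Compound list

1 | cyclohex-2-en-1-one | O=C1C=CCCC1 | starting material
2 | diethylzinc | CC[Zn]CC | starting material
3 | ethylzinc (3R)-3-ethylcyclohex-1-en-1-olate | CC[Zn]OC1=C[C@H](CC)CCC1 | intermediate
4 | [(3R)-3-ethylcyclohex-1-en-1-yl]oxy(trimethyl)silane | C[Si](C)(C)OC1=C[C@H](CC)CCC1 | intermediate
5 | trimethylsilyl (5R)-5-ethyl-6-hydroperoxy-6-methoxyhexanoate (both epimers at C6) | C[Si](C)(C)OC(=O)CCC[C@@H](CC)C(OC)OO | intermediate
6 | (5R)-5-ethyl-6-oxohexanoic acid | OC(=O)CCC[C@@H](CC)C=O | intermediate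
7 | trimethylsilyl (5R)-5-ethyl-6-oxohexanoate | C[Si](C)(C)OC(=O)CCC[C@@H](CC)C=O | intermediate
8 | trimethylsilyl (5R,6E)-5-ethyl-7-(Bpin)hept-6-enoate | C[Si](C)(C)OC(=O)CCC[C@@H](CC)/C=C/B1OC(C)(C)C(C)(C)O1 | intermediate
9 | (5R,6E)-5-ethyl-7-(Bpin)hept-6-enoic acid | OC(=O)CCC[C@@H](CC)/C=C/B1OC(C)(C)C(C)(C)O1 | intermediate
10 | (5R,6E)-5-ethyl-7-(Bpin)hept-6-enoyl chloride | ClC(=O)CCC[C@@H](CC)/C=C/B1OC(C)(C)C(C)(C)O1 | intermediate
11 | (6R,7E)-1-diazo-6-ethyl-8-(Bpin)oct-7-en-2-one | [N-]=[N+]=CC(=O)CCC[C@@H](CC)/C=C/B1OC(C)(C)C(C)(C)O1 | intermediate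
12 | (6R,7E)-1-bromo-6-ethyl-8-(Bpin)oct-7-en-2-one | BrCC(=O)CCC[C@@H](CC)/C=C/B1OC(C)(C)C(C)(C)O1 | intermediate
13 | (2R)-2-methylpent-4-en-1-ol | OC[C@H](C)CC=C | starting material
14 | 9-[(4R)-5-(9-borabicyclo[3.3.1]nonan-9-yloxy)-4-methylpentyl]-9-borabicyclo[3.3.1]nonane | C[C@H](CCCB1C2CCCC1CCC2)COB1C2CCCC1CCC2 | intermediate
15 | (2R,11R,12E)-11-ethyl-1-hydroxy-2-methyl-13-(Bpin)tridec-12-en-7-one | OC[C@H](C)CCCCC(=O)CCC[C@@H](CC)/C=C/B1OC(C)(C)C(C)(C)O1 | intermediate
16 | (2R,11R,12E)-11-ethyl-2-methyl-7-oxo-13-(Bpin)tridec-12-enal | O=C[C@H](C)CCCCC(=O)CCC[C@@H](CC)/C=C/B1OC(C)(C)C(C)(C)O1 | intermediate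
17 | (2S)-2-hydroxypentanoic acid | CCC[C@H](O)C(=O)O | starting material
18 | 2-bromopropanoyl bromide (racemic) | CC(Br)C(=O)Br | starting material
19 | (2S)-2-[(2-bromopropanoyl)oxy]pentanoic acid (both epimers at the CHBr carbon) | CCC[C@H](OC(=O)C(C)Br)C(=O)O | intermediate
20 | prop-2-yn-1-ol | OCC#C | starting material
21 | but-3-en-1-ylmagnesium bromide | C=CCC[Mg]Br | starting material
22 | bromomagnesium (2Z)-2-[(bromomagnesio)methylidene]hex-5-en-1-olate | Br[Mg]/C=C(\CO[Mg]Br)CCC=C | intermediate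
23 | (2Z)-2-(iodomethylidene)hex-5-en-1-ol | I/C=C(\CO)CCC=C | intermediate
24 | (1Z)-1-iodo-2-(methoxymethyl)hexa-1,5-diene | I/C=C(\COC)CCC=C | intermediate
25 | (S)-2-(chloromethyl)oxirane ((S)-epichlorohydrin) | ClC[C@@H]1CO1 | starting material
26 | vinylmagnesium bromide | C=C[Mg]Br | starting material
27 | (2S)-1-chloropent-4-en-2-ol | C=CC[C@H](O)CCl | intermediate
28 | (2S,4E,8Z)-1-chloro-9-iodo-8-(methoxymethyl)nona-4,8-dien-2-ol | I/C=C(\COC)CC/C=C/C[C@H](O)CCl | intermediate
29 | (2S,4E,8Z)-1-azido-9-iodo-8-(methoxymethyl)nona-4,8-dien-2-ol | I/C=C(\COC)CC/C=C/C[C@H](O)CN=[N+]=[N-] | intermediate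
30 | (2S)-1-azido-3-{(2S,3S)-3-[(3Z)-4-iodo-3-(methoxymethyl)but-3-en-1-yl]oxiran-2-yl}propan-2-ol | I/C=C(\COC)CC[C@@H]1O[C@H]1C[C@H](O)CN=[N+]=[N-] | intermediate
31 | (2S,4S,5R,8Z)-1-azido-9-iodo-8-(methoxymethyl)non-8-ene-2,4,5-triol | I/C=C(\COC)CC[C@@H](O)[C@@H](O)C[C@H](O)CN=[N+]=[N-] | intermediate
32 | (2S,4S,5R,8Z)-1-amino-9-iodo-8-(methoxymethyl)non-8-ene-2,4,5-triol | I/C=C(\COC)CC[C@@H](O)[C@@H](O)C[C@H](O)CN | intermediate
33 | (2S)-1-oxo-1-{[(2S,4S,5R,8Z)-2,4,5-trihydroxy-9-iodo-8-(methoxymethyl)non-8-en-1-yl]amino}pentan-2-yl 2-bromopropanoate (both epimers at the CHBr carbon) | I/C=C(\COC)CC[C@@H](O)[C@@H](O)C[C@H](O)CNC(=O)[C@H](CCC)OC(=O)C(C)Br | intermediate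
34 | triphenylphosphonium bromide formed from 33 at its CHBr carbon | I/C=C(\COC)CC[C@@H](O)[C@@H](O)C[C@H](O)CNC(=O)[C@H](CCC)OC(=O)C(C)[P+](c1ccccc1)(c1ccccc1)c1ccccc1.[Br-] | intermediate
35 | (2S)-1-oxo-1-{[(2S,4S,5R,8Z)-2,4,5-trihydroxy-9-iodo-8-(methoxymethyl)non-8-en-1-yl]amino}pentan-2-yl (2E,4R,13R,14E)-13-ethyl-2,4-dimethyl-9-oxo-15-(Bpin)pentadeca-2,14-dienoate | I/C=C(\COC)CC[C@@H](O)[C@@H](O)C[C@H](O)CNC(=O)[C@H](CCC)OC(=O)/C(C)=C/[C@H](C)CCCCC(=O)CCC[C@@H](CC)/C=C/B1OC(C)(C)C(C)(C)O1 | intermediate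
36 | (2S,6S,8S,9R,12Z,14E,16R,25R,26E)-16-ethyl-6,8,9-trihydroxy-12-(methoxymethyl)-25,27-dimethyl-2-propyl-1-oxa-4-azacyclooctacosa-12,14,26-triene-3,20,28-trione | CCC[C@@H]1OC(=O)/C(C)=C/[C@H](C)CCCCC(=O)CCC[C@@H](CC)/C=C/C=C(\COC)CC[C@@H](O)[C@@H](O)C[C@H](O)CNC1=O | target

## Step count and risks

Total step count: 17. Longest linear sequence: 9 steps (steps 8, 9, 11, 12, 13, 14, 15, 16, 17).

The three steps most likely to fail:

**Step 13 (the proposed new anti-dihydroxylation).** The catalyst and the existing C2 centre may be mismatched. Water may open the epoxide at the proximal carbon. The C2 hydroxyl may close onto C5 to give a tetrahydrofuran. The fallback uses known chemistry, sets out from 29 and comes back at 31. Boc2O and DMAP in CH2Cl2 give tert-butyl (2S,4E,8Z)-1-azido-9-iodo-8-(methoxymethyl)nona-4,8-dien-2-yl carbonate F1. Shi epoxidation (D-fructose-derived ketone, Oxone, K2CO3, MeCN/dimethoxymethane/buffer, 0 °C) gives the (R,R)-epoxy carbonate F2, the epoxide opposite to 30. BF3·OEt2 in CH2Cl2 at −40 °C makes the carbonate carbonyl oxygen open the epoxide at the proximal carbon (6-exo, inversion) with loss of isobutene, giving the six-membered cyclic carbonate F3. K2CO3 in MeOH then gives 31.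

**Step 5 (the 1,2-shift union).** The α-bromo enolate may be captured too slowly by the borane, a cage bond may migrate, or the borinate oxygen may interfere. The fallback sets out from 12 and 13 and comes back at 15. Visible-light atom-transfer radical addition (fac-Ir(ppy)3, blue LED, LiBr, DMF/H2O) of the bromomethyl ketone to the terminal alkene gives the secondary bromide (2R,11R,12E)-4-bromo-11-ethyl-1-hydroxy-2-methyl-13-(Bpin)tridec-12-en-7-one F4. (Me3Si)3SiH and AIBN in toluene at 80 °C then remove the bromine to give 15.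

**Step 17 (macrocyclisation).** Oligomerisation or protodeboronation may win at this ring size. The fallback closes the ring at the amide instead, sets out from 16, 19 and 32 and comes back at 36. Acid 19 and PPh3 give [1-{[(1S)-1-carboxybutyl]oxy}-1-oxopropan-2-yl]triphenylphosphonium bromide F5. Wittig reaction with 16 (Et3N, CH2Cl2) gives (2S)-2-{[(2E,4R,13R,14E)-13-ethyl-2,4-dimethyl-9-oxo-15-(Bpin)pentadeca-2,14-dienoyl]oxy}pentanoic acid F6. Intermolecular Suzuki–Miyaura coupling with 32 (Pd(PPh3)4, TlOEt, THF/H2O) gives the seco amino acid (2S)-2-{[(2E,4R,13R,14E,16Z,20R,21S,23S)-24-amino-13-ethyl-20,21,23-trihydroxy-17-(methoxymethyl)-2,4-dimethyl-9-oxotetracosa-2,14,16-trienoyl]oxy}pentanoic acid F7. Macrolactamisation (DEPBT, iPr2NEt, DMF, 1 mM) then gives 36.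

Further compounds
F1 | step 13 | tert-butyl (2S,4E,8Z)-1-azido-9-iodo-8-(methoxymethyl)nona-4,8-dien-2-yl carbonate | I/C=C(\COC)CC/C=C/C[C@H](OC(=O)OC(C)(C)C)CN=[N+]=[N-]
F2 | step 13 | tert-butyl (2S)-1-azido-3-{(2R,3R)-3-[(3Z)-4-iodo-3-(methoxymethyl)but-3-en-1-yl]oxiran-2-yl}propan-2-yl carbonate | I/C=C(\COC)CC[C@H]1O[C@@H]1C[C@H](OC(=O)OC(C)(C)C)CN=[N+]=[N-]
F3 | step 13 | (4S,6S)-4-(azidomethyl)-6-[(1R,4Z)-1-hydroxy-5-iodo-4-(methoxymethyl)pent-4-en-1-yl]-1,3-dioxan-2-one | I/C=C(\COC)CC[C@@H](O)[C@@H]1C[C@@H](CN=[N+]=[N-])OC(=O)O1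
F4 | step 5 | (2R,11R,12E)-4-bromo-11-ethyl-1-hydroxy-2-methyl-13-(Bpin)tridec-12-en-7-one (both epimers at C4) | OC[C@H](C)CC(Br)CCC(=O)CCC[C@@H](CC)/C=C/B1OC(C)(C)C(C)(C)O1
F5 | step 17 | [1-{[(1S)-1-carboxybutyl]oxy}-1-oxopropan-2-yl]triphenylphosphonium bromide | CCC[C@H](OC(=O)C(C)[P+](c1ccccc1)(c1ccccc1)c1ccccc1)C(=O)O.[Br-]
F6 | step 17 | (2S)-2-{[(2E,4R,13R,14E)-13-ethyl-2,4-dimethyl-9-oxo-15-(Bpin)pentadeca-2,14-dienoyl]oxy}pentanoic acid | CCC[C@H](OC(=O)/C(C)=C/[C@H](C)CCCCC(=O)CCC[C@@H](CC)/C=C/B1OC(C)(C)C(C)(C)O1)C(=O)O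
F7 | step 17 | (2S)-2-{[(2E,4R,13R,14E,16Z,20R,21S,23S)-24-amino-13-ethyl-20,21,23-trihydroxy-17-(methoxymethyl)-2,4-dimethyl-9-oxotetracosa-2,14,16-trienoyl]oxy}pentanoic acid | CCC[C@H](OC(=O)/C(C)=C/[C@H](C)CCCCC(=O)CCC[C@@H](CC)/C=C/C=C(\COC)CC[C@@H](O)[C@@H](O)C[C@H](O)CN)C(=O)O
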